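**Plan**

1. Rings are lettered A to H from the 3,5-dihydroxyphenoxy end. C1 of each ring B to H is the carbon whose oxygen leads back to the preceding ring. All twenty hydroxyls are carried as methyl ethers and freed last with BBr3.
2. Enabling feature: ring H is a 2-aryloxyphloroglucinol, with C1 (oxygen of ring G) between the hydroxyl carbons C2 and C6 and the third hydroxyl on C4. Seen as the enol of a cyclohexane-1,3,5-trione, C1 is the CH of a malonate, C2 and C6 are its ester carbons, and C3–C4–C5 is the CH2–CO–CH2 of a 3-oxopentanedioate. Ring H is therefore cut at C2–C3 and C5–C6, and the G–O–H ether at O–C1(H), an alkylation on sp3 carbon.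
3. The three crowded ethers C2(B)–O–C1(C), C2(D)–O–C1(E) and C2(F)–O–C1(G) are cut at their C2–O bonds (Ullmann coupling of an aryl bromide with a 2,6-dimethoxyphenol). This leaves dimers A–B, C–D, E–F and G–H, of which C–D and E–F are the same building block.
4. Inside A–B and C–D/E–F the ether is cut at the carbon of the unhindered ring, C1(A)–O and C4(C or E)–O (Chan–Evans–Lam coupling of an arylboronic acid with 6-bromo-2,3,4-trimethoxyphenol).
5. Forward: seven rings come from bought benzenes and only ring H is built (step 9). The chain then grows from the H end, G–H to E–H to C–H to A–H, in three hydrogenolysis/Ullmann rounds.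
6. The target has no stereocentre and no configurationally stable axis, so no stereochemistry has to be set.

Key step: step 9

Remark: the boron-bound intermediate of the last step is drawn in idealised form with one BBr2 group on every oxygen. Neighbouring oxygens may share a boron atom, which changes nothing after hydrolysis.

**Step 1**
Reactants: 1 2,3,4-trimethoxybenzaldehyde
Product: 3 2,3,4-trimethoxyphenol, via 2,3,4-trimethoxyphenyl formate 2 (not isolated)
Conditions: mCPBA, CH2Cl2, 0 °C to rt; aq. NaHCO3 wash; then K2CO3 (cat.), MeOH, rt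
Reagents that add atoms: mCPBA (3-chloroperoxybenzoic acid), OOC(=O)c1cccc(Cl)c1
Why: Baeyer–Villiger oxidation of an electron-rich benzaldehyde goes with aryl migration to the aryl formate, and base-catalysed methanolysis then frees the phenol (overall a Dakin-type CHO-to-OH exchange) without touching the methyl ethers.

**Step 2**
Reactants: 3 2,3,4-trimethoxyphenol
Product: 4 6-bromo-2,3,4-trimethoxyphenol
Conditions: NBS (1.0 equiv), i-Pr2NH (10 mol %), CH2Cl2, 0 °C to rt
Reagents that add atoms: N-bromosuccinimide, O=C1CCC(=O)N1Br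
Why: In this amine-catalysed ortho-bromination of a phenol, the N-bromoamine made in situ is hydrogen-bonded to the free OH and should deliver bromine to C6, the only open ortho position (para is blocked by OMe), rather than to C5, which only methoxy groups activate.

**Step 3**
Reactants: 4 6-bromo-2,3,4-trimethoxyphenol; 5 (3,5-dimethoxyphenyl)boronic acid
Product: 6 1-bromo-2-(3,5-dimethoxyphenoxy)-3,4,5-trimethoxybenzene (ring A–B bromide)
Conditions: Cu(OAc)2 (2 equiv), pyridine (5 equiv), 4 Å MS, CH2Cl2, dry air, rt
Reagents that add atoms: none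
Why: Chan–Evans–Lam oxidative O-arylation runs at room temperature through an aryl–copper phenoxide, accepts phenols flanked by halogen and alkoxy groups, and leaves the C–Br bond untouched for the later Ullmann step.

**Step 4**
Reactants: 7 4-bromo-2,6-dimethoxyphenol
Product: 8 2-(benzyloxy)-5-bromo-1,3-dimethoxybenzene
Conditions: BnBr, K2CO3, DMF, 60 °C
Reagents that add atoms: benzyl bromide, BrCc1ccccc1
Why: This is a Williamson ether synthesis on a phenoxide, and benzyl is the one temporary mask that hydrogenolysis can later remove beside methyl and diaryl ethers.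

**Step 5**
Reactants: 8 2-(benzyloxy)-5-bromo-1,3-dimethoxybenzene
Product: 11 [4-(benzyloxy)-3,5-dimethoxyphenyl]boronic acid, via aryllithium 9 (not isolated), via lithium aryltriisopropoxyborate 10 (not isolated)
Conditions: n-BuLi, THF, −78 °C; B(Oi-Pr)3, −78 °C to rt; 1 M HCl
Reagents that add atoms: triisopropyl borate, CC(C)OB(OC(C)C)OC(C)C; water, O
Why: Bromine–lithium exchange at −78 °C is much faster than benzylic deprotonation, and trapping the aryllithium with a trialkyl borate followed by acidic hydrolysis is the standard boronic acid synthesis.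

**Step 6**
Reactants: 11 [4-(benzyloxy)-3,5-dimethoxyphenyl]boronic acid; 4 6-bromo-2,3,4-trimethoxyphenol
Product: 12 2-[4-(benzyloxy)-3,5-dimethoxyphenoxy]-1-bromo-3,4,5-trimethoxybenzene (dimer bromide used as rings E–F and again as rings C–D)
Conditions: Cu(OAc)2 (2 equiv), pyridine (5 equiv), 4 Å MS, CH2Cl2, dry air, rt
Reagents that add atoms: none
Why: This is the same Chan–Evans–Lam O-arylation as in step 3, again with a boronic acid that has two ortho hydrogens so that only the phenol partner is crowded, and again with retention of C–Br.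

**Step 7**
Reactants: 11 [4-(benzyloxy)-3,5-dimethoxyphenyl]boronic acid
Product: 13 4-(benzyloxy)-3,5-dimethoxyphenol
Conditions: 30% aq. H2O2, THF, 0 °C to rt
Reagents that add atoms: hydrogen peroxide, OO
Why: In this ipso-hydroxylation of an arylboronic acid, hydroperoxide adds to boron, the aryl group migrates from boron to oxygen and the borate ester hydrolyses, so the oxygen lands exactly on C4 of the future ring G.

**Step 8**
Reactants: 13 4-(benzyloxy)-3,5-dimethoxyphenol; 14 dimethyl 2-chloropropanedioate
Product: 15 dimethyl 2-[4-(benzyloxy)-3,5-dimethoxyphenoxy]propanedioate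
Conditions: K2CO3, DMF, 50 °C
Reagents that add atoms: none
Why: Williamson-type SN2 alkylation of a phenoxide by a 2-halomalonate is a standard route to aryloxymalonates, it makes the ether to the future C1 of ring H on an unhindered sp3 carbon, and the chloride is preferred to the bromide because it should not transfer halogen to the electron-rich ring.

**Step 9**
Reactants: 15 dimethyl 2-[4-(benzyloxy)-3,5-dimethoxyphenoxy]propanedioate; 16 dimethyl 3-oxopentanedioate
Product: 18 dimethyl 5-[4-(benzyloxy)-3,5-dimethoxyphenoxy]-2,4,6-trihydroxybenzene-1,3-dicarboxylate, via acyclic dioxoheptanedioate triester 17 (not isolated)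
Conditions: 16 (1.5 equiv) preformed as its sodium enolate with NaOMe (1.5 equiv) in MeOH, added slowly to 15 in MeOH–toluene at reflux; then NaOMe (1.5 equiv), MeOH distilled out against toluene, 110 °C; 1 M HCl, 0 °C
Reagents that add atoms: none
Why: The preformed sodium enolate of 16 attacks one ester carbonyl of 15 and expels methoxide (intermolecular Claisen acylation, first new bond C2–C3 of ring H) to give 17 as its stabilised enolate. With the second charge of NaOMe the remaining CH2 of 17 is enolised and attacks the second malonate ester in a Dieckmann-type 6-exo-trig closure (second new bond C5–C6), and the cyclohexane-1,3,5-trione so formed tautomerises to the benzenetriol, whose phenoxide is the thermodynamic sink of an otherwise reversible sequence. The closest known reaction is the classical alkoxide-mediated cyclocondensation of dialkyl malonates with dialkyl 3-oxopentanedioates to 2,4,6-trihydroxybenzene-1,3-dicarboxylates; here the malonate only carries an aryloxy group on its central carbon, which keeps the one hydrogen needed for aromatisation. No stereocentre is created in 18, since the two labile centres of 17 are lost on aromatisation. The step needs C- rather than O-acylation in the closure, cross- rather than self-condensation of 16, and an un-enolised 15: pyranone lactones from O-attack are reopened by methoxide while the phenoxide is not, 16 is kept as its enolate (ketone masked) and dilute by slow addition, and base matched to the more acidic 16 leaves 15 neutral with its esters further activated by the α-aryloxy oxygen. Methyl esters matched to NaOMe make transesterification degenerate, and the benzyl and methyl ethers of ring G are inert to alkoxide.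

**Step 10**
Reactants: 18 dimethyl 5-[4-(benzyloxy)-3,5-dimethoxyphenoxy]-2,4,6-trihydroxybenzene-1,3-dicarboxylate
Product: 20 2-[4-(benzyloxy)-3,5-dimethoxyphenoxy]benzene-1,3,5-triol, via trihydroxybenzenedicarboxylic acid 19 (not isolated)
Conditions: 2 M aq. KOH, reflux, Ar; then 6 M HCl to pH 1, 80 °C
Reagents that add atoms: none
Why: Ester saponification is followed by protodecarboxylation of a phloroglucinolcarboxylic acid, which loses CO2 readily on warming in acid because its keto tautomer is a β-keto acid, while exclusion of air protects the electron-rich triol.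

**Step 11**
Reactants: 20 2-[4-(benzyloxy)-3,5-dimethoxyphenoxy]benzene-1,3,5-triol
Product: 21 2-[4-(benzyloxy)-3,5-dimethoxyphenoxy]-1,3,5-trimethoxybenzene
Conditions: Me2SO4, K2CO3, acetone, reflux
Reagents that add atoms: dimethyl sulfate, COS(=O)(=O)OC
Why: Exhaustive Williamson O-methylation with the hard electrophile Me2SO4 and K2CO3 in acetone is the standard way to turn phloroglucinols into their trimethyl ethers with little C-methylation.

**Step 12**
Reactants: 21 2-[4-(benzyloxy)-3,5-dimethoxyphenoxy]-1,3,5-trimethoxybenzene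
Product: 22 2,6-dimethoxy-4-(2,4,6-trimethoxyphenoxy)phenol (ring G–H phenol)
Conditions: H2 (1 atm), 10% Pd/C, EtOAc–MeOH, rt
Reagents that add atoms: none
Why: Catalytic hydrogenolysis cleaves only the benzylic C–O bond, since methyl and diaryl ethers are inert and no halogen is present.

**Step 13**
Reactants: 22 2,6-dimethoxy-4-(2,4,6-trimethoxyphenoxy)phenol; 12 dimer bromide
Product: 23 2-(benzyloxy)-5-{6-[2,6-dimethoxy-4-(2,4,6-trimethoxyphenoxy)phenoxy]-2,3,4-trimethoxyphenoxy}-1,3-dimethoxybenzene (ring E–H tetramer benzyl ether)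
Conditions: CuI (20 mol %), picolinic acid (40 mol %), K3PO4, DMSO, 100 °C, Ar; 12 in excess (1.5 equiv)
Reagents that add atoms: none
Why: This Ullmann-type diaryl ether synthesis uses CuI and picolinic acid, a ligand system suited to ortho-substituted partners, the single OH and single C–Br in the flask fix the regiochemistry, and the readily made bromide is used in excess.

**Step 14**
Reactants: 23 ring E–H tetramer benzyl ether
Product: 24 4-{6-[2,6-dimethoxy-4-(2,4,6-trimethoxyphenoxy)phenoxy]-2,3,4-trimethoxyphenoxy}-2,6-dimethoxyphenol (ring E–H tetramer phenol)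
Conditions: H2 (1 atm), 10% Pd/C, THF–MeOH, rt
Reagents that add atoms: none
Why: Catalytic hydrogenolysis of the only benzyl ether proceeds as in step 12, the bromine having been consumed in the coupling.

**Step 15**
Reactants: 24 ring E–H tetramer phenol; 12 dimer bromide
Product: 25 ring C–H hexamer benzyl ether (24 with its phenolic H replaced by the 2-[4-(benzyloxy)-3,5-dimethoxyphenoxy]-3,4,5-trimethoxyphenyl group)
Conditions: CuI (20 mol %), picolinic acid (40 mol %), K3PO4, DMSO, 100 °C, Ar; 12 in excess (1.5 equiv)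
Reagents that add atoms: none
Why: This is a second Ullmann-type etherification between the same two reacting termini as in step 13, so the local steric and electronic situation at the new C2(D)–O–C1(E) bond is unchanged.

**Step 16**
Reactants: 25 ring C–H hexamer benzyl ether
Product: 26 ring C–H hexamer phenol (free OH on C1 of ring C)
Conditions: H2 (1 atm), 10% Pd/C, THF–MeOH, rt
Reagents that add atoms: none
Why: Catalytic hydrogenolysis of the single benzyl ether leaves the fifteen methyl and five diaryl ethers untouched.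

**Step 17**
Reactants: 26 ring C–H hexamer phenol; 6 ring A–B bromide
Product: 27 eicosa-O-methyl octamer (26 with its phenolic H replaced by the 2-(3,5-dimethoxyphenoxy)-3,4,5-trimethoxyphenyl group)
Conditions: CuI (20 mol %), picolinic acid (40 mol %), K3PO4, DMSO, 100 °C, Ar; 6 in excess (2 equiv)
Reagents that add atoms: none
Why: This third Ullmann-type etherification is of the same kind as steps 13 and 15, closes the last ether C2(B)–O–C1(C), and completes the A to H chain.

**Step 18**
Reactants: 27 eicosa-O-methyl octamer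
Product: 29 target octamer CNP0319661.0, via eicosakis(dibromoboryl) ether 28 (not isolated)
Conditions: BBr3 (60 equiv), CH2Cl2, −78 °C to rt, Ar; then ice–water; Sephadex LH-20 under Ar
Reagents that add atoms: none
Why: In this Lewis-acid cleavage of aryl methyl ethers each OMe binds BBr3 and loses MeBr by bromide attack on methyl, the diaryl ether bonds offer no sp3 carbon for such attack, and hydrolysis of the aryl borates frees the twenty phenols.

**Compound list**

1 | 2,3,4-trimethoxybenzaldehyde | COc1ccc(C=O)c(OC)c1OC | starting material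
2 | 2,3,4-trimethoxyphenyl formate | COc1ccc(OC=O)c(OC)c1OC | intermediate
3 | 2,3,4-trimethoxyphenol | COc1ccc(O)c(OC)c1OC | intermediate
4 | 6-bromo-2,3,4-trimethoxyphenol | COc1cc(Br)c(O)c(OC)c1OC | intermediate
5 | (3,5-dimethoxyphenyl)boronic acid | COc1cc(OC)cc(B(O)O)c1 | starting material
6 | 1-bromo-2-(3,5-dimethoxyphenoxy)-3,4,5-trimethoxybenzene (ring A–B bromide) | COc1cc(OC)cc(Oc2c(Br)cc(OC)c(OC)c2OC)c1 | intermediate
7 | 4-bromo-2,6-dimethoxyphenol | COc1cc(Br)cc(OC)c1O | starting material
8 | 2-(benzyloxy)-5-bromo-1,3-dimethoxybenzene | COc1cc(Br)cc(OC)c1OCc1ccccc1 | intermediate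
9 | [4-(benzyloxy)-3,5-dimethoxyphenyl]lithium | COc1cc([Li])cc(OC)c1OCc1ccccc1 | intermediate
10 | lithium [4-(benzyloxy)-3,5-dimethoxyphenyl]triisopropoxyborate | [Li+].COc1cc([B-](OC(C)C)(OC(C)C)OC(C)C)cc(OC)c1OCc1ccccc1 | intermediate
11 | [4-(benzyloxy)-3,5-dimethoxyphenyl]boronic acid | COc1cc(B(O)O)cc(OC)c1OCc1ccccc1 | intermediate
12 | 2-[4-(benzyloxy)-3,5-dimethoxyphenoxy]-1-bromo-3,4,5-trimethoxybenzene (dimer bromide, rings E–F and C–D) | COc1cc(Oc2c(Br)cc(OC)c(OC)c2OC)cc(OC)c1OCc1ccccc1 | intermediate
13 | 4-(benzyloxy)-3,5-dimethoxyphenol | COc1cc(O)cc(OC)c1OCc1ccccc1 | intermediate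
14 | dimethyl 2-chloropropanedioate | COC(=O)C(Cl)C(=O)OC | starting material
15 | dimethyl 2-[4-(benzyloxy)-3,5-dimethoxyphenoxy]propanedioate | COC(=O)C(Oc1cc(OC)c(OCc2ccccc2)c(OC)c1)C(=O)OC | intermediate
16 | dimethyl 3-oxopentanedioate | COC(=O)CC(=O)CC(=O)OC | starting material
17 | dimethyl 2-[4-(benzyloxy)-3,5-dimethoxyphenoxy]-4-(methoxycarbonyl)-3,5-dioxoheptanedioate (C2 and C4 labile, enolised) | COC(=O)CC(=O)C(C(=O)OC)C(=O)C(Oc1cc(OC)c(OCc2ccccc2)c(OC)c1)C(=O)OC | intermediate
18 | dimethyl 5-[4-(benzyloxy)-3,5-dimethoxyphenoxy]-2,4,6-trihydroxybenzene-1,3-dicarboxylate | COC(=O)c1c(O)c(C(=O)OC)c(O)c(Oc2cc(OC)c(OCc3ccccc3)c(OC)c2)c1O | intermediate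
19 | 5-[4-(benzyloxy)-3,5-dimethoxyphenoxy]-2,4,6-trihydroxybenzene-1,3-dicarboxylic acid | OC(=O)c1c(O)c(C(O)=O)c(O)c(Oc2cc(OC)c(OCc3ccccc3)c(OC)c2)c1O | intermediate
20 | 2-[4-(benzyloxy)-3,5-dimethoxyphenoxy]benzene-1,3,5-triol | Oc1cc(O)c(Oc2cc(OC)c(OCc3ccccc3)c(OC)c2)c(O)c1 | intermediate
21 | 2-[4-(benzyloxy)-3,5-dimethoxyphenoxy]-1,3,5-trimethoxybenzene | COc1cc(OC)c(Oc2cc(OC)c(OCc3ccccc3)c(OC)c2)c(OC)c1 | intermediate
22 | 2,6-dimethoxy-4-(2,4,6-trimethoxyphenoxy)phenol (ring G–H phenol) | COc1cc(OC)c(Oc2cc(OC)c(O)c(OC)c2)c(OC)c1 | intermediate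
23 | ring E–H tetramer benzyl ether | COc1cc(Oc2c(Oc3c(OC)cc(Oc4c(OC)cc(OC)cc4OC)cc3OC)cc(OC)c(OC)c2OC)cc(OC)c1OCc1ccccc1 | intermediate
24 | ring E–H tetramer phenol | COc1cc(Oc2c(Oc3c(OC)cc(Oc4c(OC)cc(OC)cc4OC)cc3OC)cc(OC)c(OC)c2OC)cc(OC)c1O | intermediate
25 | ring C–H hexamer benzyl ether | COc1cc(Oc2c(Oc3c(OC)cc(Oc4c(Oc5c(OC)cc(Oc6c(OC)cc(OC)cc6OC)cc5OC)cc(OC)c(OC)c4OC)cc3OC)cc(OC)c(OC)c2OC)cc(OC)c1OCc1ccccc1 | intermediate
26 | ring C–H hexamer phenol | COc1cc(Oc2c(Oc3c(OC)cc(Oc4c(Oc5c(OC)cc(Oc6c(OC)cc(OC)cc6OC)cc5OC)cc(OC)c(OC)c4OC)cc3OC)cc(OC)c(OC)c2OC)cc(OC)c1O | intermediate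
27 | eicosa-O-methyl ether of the target (rings A–H) | COc1cc(OC)cc(Oc2c(Oc3c(OC)cc(Oc4c(Oc5c(OC)cc(Oc6c(Oc7c(OC)cc(Oc8c(OC)cc(OC)cc8OC)cc7OC)cc(OC)c(OC)c6OC)cc5OC)cc(OC)c(OC)c4OC)cc3OC)cc(OC)c(OC)c2OC)c1 | intermediate
28 | eicosakis(dibromoboryl) ether of the target (idealised) | BrB(Br)Oc1cc(OB(Br)Br)cc(Oc2c(Oc3c(OB(Br)Br)cc(Oc4c(Oc5c(OB(Br)Br)cc(Oc6c(Oc7c(OB(Br)Br)cc(Oc8c(OB(Br)Br)cc(OB(Br)Br)cc8OB(Br)Br)cc7OB(Br)Br)cc(OB(Br)Br)c(OB(Br)Br)c6OB(Br)Br)cc5OB(Br)Br)cc(OB(Br)Br)c(OB(Br)Br)c4OB(Br)Br)cc3OB(Br)Br)cc(OB(Br)Br)c(OB(Br)Br)c2OB(Br)Br)c1 | intermediate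
29 | CNP0319661.0, octamer A–H with twenty free hydroxyls (achiral) | Oc1cc(O)cc(Oc2c(Oc3c(O)cc(Oc4c(Oc5c(O)cc(Oc6c(Oc7c(O)cc(Oc8c(O)cc(O)cc8O)cc7O)cc(O)c(O)c6O)cc5O)cc(O)c(O)c4O)cc3O)cc(O)c(O)c2O)c1 | target

**Step count**

Total step count: 18.
Longest linear sequence: 14 steps (7 → 8 → 11 → 13 → 15 → 18 → 20 → 21 → 22 → 23 → 24 → 25 → 26 → 27 → 29; steps 4, 5 and 7 to 18).

**Steps most likely to fail**

1. Step 9.
   - Risk: self-condensation of the ketodiester may outrun the cross-acylation. Enolisation of the aryloxymalonate may mute its ester carbonyls. The closure may also run through an enol oxygen.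
   - Fallback: it sets out from 13 and comes back at 21, and it gives up ring construction. 1,3,5-Trimethoxybenzene is iodinated with N-iodosuccinimide in MeCN to 2-iodo-1,3,5-trimethoxybenzene F1. An excess of F1 is then coupled with phenol 13 under CuI, picolinic acid and K3PO4 in DMSO at 110 °C.
   - Because 13 has two free ortho positions, only one partner of this Ullmann etherification is hindered. The coupling gives 21 directly and bypasses 15, 18 and 20.

2. Step 13.
   - Risk: activation of the electron-rich C–Br bond beside the ortho aryloxy group may be slow. Protodebromination and oxidation of the 2,6-dimethoxyphenol by traces of oxygen may then take over.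
   - Fallback: it sets out from 12 and comes back at 23, and it inverts the polarity of ring F. Bromine–lithium exchange on 12 (n-BuLi, THF, −78 °C) gives the aryllithium F2. B(Oi-Pr)3 converts it into the lithium triisopropoxyborate F3, and 1 M HCl releases {2-[4-(benzyloxy)-3,5-dimethoxyphenoxy]-3,4,5-trimethoxyphenyl}boronic acid F4.
   - F4 is then joined to phenol 22 by Chan–Evans–Lam coupling (Cu(OAc)2, pyridine, 4 Å MS, CH2Cl2, rt). The hot, basic halide coupling is replaced by an oxidative coupling at room temperature.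

3. Step 18.
   - Risk: cleavage of the twenty ethers may stay incomplete once polyborates precipitate. The free polyphenol may also be lost to air oxidation during isolation.
   - Fallback: it sets out from 27 and comes back at 29. The crude material from the BBr3 treatment (through 28) is not purified but acetylated at once (Ac2O, pyridine, rt) to the eicosaacetate F5.
   - F5 is oxidation-stable and can be chromatographed on silica, so partly methylated material can be separated and resubmitted. Acid-catalysed methanolysis of F5 (cat. HCl, degassed MeOH, 40 °C, Ar) and evaporation then release 29 without a chromatographic step on the free phenol.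

**Further compounds**
F1 | step 9 | 2-iodo-1,3,5-trimethoxybenzene | COc1cc(OC)c(I)c(OC)c1
F2 | step 13 | {2-[4-(benzyloxy)-3,5-dimethoxyphenoxy]-3,4,5-trimethoxyphenyl}lithium | COc1cc(Oc2c([Li])cc(OC)c(OC)c2OC)cc(OC)c1OCc1ccccc1
F3 | step 13 | lithium {2-[4-(benzyloxy)-3,5-dimethoxyphenoxy]-3,4,5-trimethoxyphenyl}triisopropoxyborate | [Li+].COc1cc(Oc2c([B-](OC(C)C)(OC(C)C)OC(C)C)cc(OC)c(OC)c2OC)cc(OC)c1OCc1ccccc1
F4 | step 13 | {2-[4-(benzyloxy)-3,5-dimethoxyphenoxy]-3,4,5-trimethoxyphenyl}boronic acid | COc1cc(Oc2c(B(O)O)cc(OC)c(OC)c2OC)cc(OC)c1OCc1ccccc1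
F5 | step 18 | eicosaacetate of the target | CC(=O)Oc1cc(OC(C)=O)cc(Oc2c(Oc3c(OC(C)=O)cc(Oc4c(Oc5c(OC(C)=O)cc(Oc6c(Oc7c(OC(C)=O)cc(Oc8c(OC(C)=O)cc(OC(C)=O)cc8OC(C)=O)cc7OC(C)=O)cc(OC(C)=O)c(OC(C)=O)c6OC(C)=O)cc5OC(C)=O)cc(OC(C)=O)c(OC(C)=O)c4OC(C)=O)cc3OC(C)=O)cc(OC(C)=O)c(OC(C)=O)c2OC(C)=O)c1
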